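## Structural features

The target 20 has one carbocycle, a cyclopent-2-enone made of C8–C12 (prostanoid numbering): C9 is the ketone, C10=C11 the ring alkene with bromine on C10, C12 a quaternary carbon, and C8 carries the exocyclic C7=C8 alkene. The ketone is cross-conjugated, to C10=C11 on one side and to the (5E,7E)-dienylidene C8=C7–C6=C5 on the other, which continues through C4–C2 to the methyl ester C1. C12 is the only stereocentre (R); it bears the acetoxy group and the (Z)-oct-2-enyl chain C13–C20 (C14=C15 Z). Because C12 sits between two sp2 ring carbons (C8 and C11), no neighbouring stereocentre or α-hydrogen can relay stereochemistry, so its configuration must come from a reagent or catalyst. Fragile groups are the tertiary, doubly allylic acetate (ionisation, especially by zerovalent palladium), the α-bromoenone, the dienone (electrophilic at C11, C7 and C5, geometrically labile at C7=C8) and the skipped Z alkene. The real difficulty is the ring-bound quaternary carbinol C12 next to a geometrically defined 7E alkylidene, together with placing bromine on C10 in a molecule that holds three other C=C bonds. The key step exploits the fact that C9 is a single carbonyl carbon lying between two sp2 carbons, C10 and C8: it can be carbon monoxide, and taking it out opens the ring to an acyclic triene in which C12 is an ordinary tertiary ether carbon.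

## Logic of the disconnections

20 ⇒ 19. The acetyl C–O bond is cut. A tertiary, doubly allylic acetate would be ionised by zerovalent palladium, so it must be the last group made. The forward step must acylate a hindered tertiary alcohol without conjugate addition to the dienone.

19 ⇒ 18. The O–CH2Ar bond is cut. The C12 oxygen has to be masked as an ether during ring construction, because a free hydroxyl would capture the acylpalladium as a butenolide. The forward step must remove the benzyl-type ether oxidatively without touching the dienone or the Z alkene.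

18 ⇒ 17 + CO (key disconnection). The bonds C9–C10 and C9–C8 are cut. The ring, the ketone and the cross-conjugated dienone vanish; what remains is an acyclic triene with one stereocentre, and the 7E problem is reduced to the E geometry of an ordinary disubstituted alkene. The forward step demands oxidative addition at C10–I only, iodine cis to C12, 5-exo acylpalladation at C8, and loss of the hydrogen on C8.

17 ⇒ 15 (through 16). The C10–I bond is exchanged for C10–Br. The symmetric dibromoalkene needs no geometric control when it is made. The forward step must exchange only the bromine cis to C12.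

15 ⇒ 14 ⇒ 13. The C10=C11 double bond is cut (dibromo-olefination), then C11 is taken back to the alcohol. C10 and both halogens come from CBr4. The aldehyde carbon is attached to a quaternary centre, so it is hindered but cannot epimerise.

13 ⇒ 9 + 12. The C6–C7 bond is cut (Heck reaction). The α chain C1–C6 becomes a separate piece, and 12 ⇒ 10 (through 11) by hydrozirconation–iodination. The forward step must give the E,E diene; β-hydride elimination can only go toward C7 because C12 bears no hydrogen.

9 ⇒ 8. The C12–O ether bond is cut. This is where the stereocentre is set: a racemic vinyl epoxide is funnelled into one enantiomer of the tertiary ether. The forward step needs attack at the tertiary allyl terminus and facial equilibration of the π-allyl that is faster than attack.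

8 ⇒ 6 (through 7). The C12–C8 bond (vinyl addition to the ketone) and the epoxide C–O bond are cut. The demand is 1,2-addition to an enolisable α-chloroketone.

6 ⇒ 5 ⇒ 4 ⇒ 1 + 2 (through 3). After oxidation-level and alkyne adjustments, the C13–C14 bond is cut (acetylide opening of the epoxide). The Z alkene is made by semi-hydrogenation while no other alkene is present.

## Other disconnections considered

Alternative 1: the first idea is to cut C7=C8. The forward key step is an aldol condensation of the C8 enolate of the protected bromo-hydroxycyclopentenone A1 with the enal A2, followed by dehydration.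
- The C8 enolate of A1 has the C12 oxygen in the β position, so β-elimination and retro-aldol pathways are built in.
- The dehydration decides 7E against 7Z in an elimination that has no stereospecific course, whereas the chosen key step transfers geometry from a defined E alkene.
- A1 still contains the quaternary carbinol C12 as a single enantiomer, so the hardest problem is only moved, at a similar step count.

Alternative 2: cut C8–C12 and take the C12 oxygen from water. The forward key step is a Piancatelli rearrangement (4π conrotatory closure) of the furylcarbinol A3 to the trans hydroxycyclopentenone A4, with the furan C3 bromine becoming C10–Br.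
- The intermediate cation is achiral, so A4 would be racemic.
- The 3-bromo and 5-alkyl groups should both slow the reaction (a less stabilised cation, and water attack at a substituted furan carbon).
- A4 has C8 as sp3, so C7=C8 would need a later dehydrogenation next to a base-labile β-hydroxy ketone, with no control of 7E.

Alternative 3: cut both C–O bonds at C9 and C12. The forward key step is a singlet-oxygen (4+2) cycloaddition to the fulvene A5, giving the endoperoxide A6, then Kornblum–DeLaMare fragmentation (only C9 carries a hydrogen) to the hydroxy dienone A7.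
- The regiochemistry of the fragmentation is unambiguous, but A6 is racemic, and a chiral base could at best resolve it with loss of half the material.
- A5 is hard to make as one regio- and geometric isomer, since condensation of a monoalkylcyclopentadienide should favour the 2-alkyl fulvene.
- Singlet oxygen can also attack C14=C15 in an ene reaction, and bromine would still have to be put on C10 of a tetraene.

Key step: step 11

Assumption: the (R,R)-configured ligand in step 5 is taken to give the (2S)-ether 9, by analogy with additions of heteroatom nucleophiles to 2-substituted vinyloxiranes under this catalyst; if the sense is the reverse, the (S,S)-ligand is used and nothing else changes.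

## Route

Step 1
Reactants: 1 hept-1-yne; 2 (±)-2-(chloromethyl)oxirane (epichlorohydrin)
Product: 4 (±)-1-chlorodec-4-yn-2-ol, via lithium hept-1-yn-1-ide 3 (not isolated)
Conditions: n-BuLi, THF, –78 °C; BF3·OEt2; then 2, –78 °C
Reagents that add atoms: none
Why: Boron-trifluoride-assisted opening of a terminal epoxide by a lithium acetylide occurs at the unsubstituted carbon and is faster than displacement of chloride; the carbinol centre is racemic, which does not matter because it is oxidised in step 3.

Step 2
Reactants: 4 (±)-1-chlorodec-4-yn-2-ol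
Product: 5 (±)-(4Z)-1-chlorodec-4-en-2-ol
Conditions: H2 (1 atm), Pd/CaCO3 poisoned with Pb(OAc)2, quinoline, EtOAc, rt
Reagents that add atoms: none
Why: Lindlar semi-hydrogenation adds hydrogen syn to the alkyne and should give the Z alkene (later C14=C15); it is done here because no other alkene is yet present, and the alkyl chloride is inert.

Step 3
Reactants: 5 (±)-(4Z)-1-chlorodec-4-en-2-ol
Product: 6 (4Z)-1-chlorodec-4-en-2-one
Conditions: Dess–Martin periodinane, CH2Cl2, 0 °C to rt
Reagents that add atoms: none
Why: Dess–Martin oxidation of the secondary alcohol under near-neutral conditions should leave the skipped Z alkene out of conjugation; 6 is used without storage.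

Step 4
Reactants: 6 (4Z)-1-chlorodec-4-en-2-one
Product: 8 (±)-2-ethenyl-2-[(2Z)-oct-2-en-1-yl]oxirane, via chlorohydrin 7 (not isolated)
Conditions: CH2=CHMgBr, THF, –78 °C; then 2 M NaOH, rt
Reagents that add atoms: vinylmagnesium bromide, C=C[Mg]Br
Why: Grignard 1,2-addition to the very electrophilic α-chloroketone should outrun enolisation at –78 °C, and the tertiary alkoxide then displaces the neighbouring primary chloride to close the epoxide; the new centre (later C12) is racemic and is corrected in step 5.

Step 5
Reactants: 8 (±)-2-ethenyl-2-[(2Z)-oct-2-en-1-yl]oxirane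
Product: 9 (2S,4Z)-2-ethenyl-2-[(4-methoxybenzyl)oxy]dec-4-en-1-ol
Conditions: Pd2(dba)3·CHCl3 (1 mol %), (R,R)-DACH-phenyl bisphosphine ligand N,N'-[(1R,2R)-cyclohexane-1,2-diyl]bis[2-(diphenylphosphanyl)benzamide] (3 mol %), Et3B (1 mol %), 4-MeOC6H4CH2OH, CH2Cl2, rt
Reagents that add atoms: 4-methoxybenzyl alcohol, COc1ccc(CO)cc1
Why: Palladium-catalysed dynamic kinetic asymmetric allylic etherification: both enantiomers of 8 ionise to π-allylpalladium alkoxides that interconvert by η3–η1–η3 exchange at the CH2 terminus, and the boron-bound alkoxide delivers the benzylic alcohol to the tertiary terminus. The chiral ligand pocket selects the face of attack and so sets C12 (S in 9, which becomes R in the ring compounds).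

Step 6
Reactants: 10 methyl hex-5-ynoate
Product: 12 methyl (5E)-6-iodohex-5-enoate, via alkenylzirconocene chloride 11 (not isolated)
Conditions: Cp2Zr(H)Cl, THF, rt; then I2, 0 °C
Reagents that add atoms: iodine, II
Why: Syn hydrozirconation of the terminal alkyne places zirconium on the terminal carbon faster than the ester is reduced, and iodinolysis with retention should give the E vinyl iodide (later C5=C6).

Step 7
Reactants: 9 (2S,4Z)-2-ethenyl-2-[(4-methoxybenzyl)oxy]dec-4-en-1-ol; 12 methyl (5E)-6-iodohex-5-enoate
Product: 13 methyl (5E,7E,9S,11Z)-9-(hydroxymethyl)-9-[(4-methoxybenzyl)oxy]heptadeca-5,7,11-trienoate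
Conditions: Pd(OAc)2 (5 mol %), Bu4NCl, K2CO3, DMF, 40 °C
Reagents that add atoms: none
Why: Heck reaction under Jeffery conditions: the alkenylpalladium adds to the terminal carbon of the vinyl group, and β-hydride elimination can only occur toward C7 (C12 has no hydrogen), which should give the E alkene with retention of the iodide geometry. The 1,2-disubstituted Z alkene is far less reactive toward insertion.

Step 8
Reactants: 13 methyl (5E,7E,9S,11Z)-9-(hydroxymethyl)-9-[(4-methoxybenzyl)oxy]heptadeca-5,7,11-trienoate
Product: 14 methyl (5E,7E,9S,11Z)-9-formyl-9-[(4-methoxybenzyl)oxy]heptadeca-5,7,11-trienoate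
Conditions: Dess–Martin periodinane, CH2Cl2, 0 °C to rt
Reagents that add atoms: none
Why: Dess–Martin oxidation of the primary alcohol; the aldehyde is attached to the quaternary C12 and has no α-hydrogen, so it cannot epimerise or enolise.

Step 9
Reactants: 14 methyl (5E,7E,9S,11Z)-9-formyl-9-[(4-methoxybenzyl)oxy]heptadeca-5,7,11-trienoate
Product: 15 methyl (5E,7E,9S,11Z)-9-(2,2-dibromoethenyl)-9-[(4-methoxybenzyl)oxy]heptadeca-5,7,11-trienoate
Conditions: CBr4, PPh3, 2,6-lutidine, CH2Cl2, 0 °C
Reagents that add atoms: carbon tetrabromide, BrC(Br)(Br)Br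
Why: Ramirez dibromo-olefination (first stage of the Corey–Fuchs sequence) converts the hindered aldehyde into the 1,1-dibromoalkene, introducing C10 and its bromine with no geometric issue; the base buffers traces of HBr so the benzylic ether survives.

Step 10
Reactants: 15 methyl (5E,7E,9S,11Z)-9-(2,2-dibromoethenyl)-9-[(4-methoxybenzyl)oxy]heptadeca-5,7,11-trienoate
Product: 17 methyl (5E,7E,9S,11Z)-9-[(Z)-2-bromo-2-iodoethenyl]-9-[(4-methoxybenzyl)oxy]heptadeca-5,7,11-trienoate, via magnesium carbenoid 16 (not isolated)
Conditions: i-PrMgCl·LiCl (1.05 equiv), THF, –78 °C; then I2, –78 °C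
Reagents that add atoms: iodine, II
Why: Bromine–magnesium exchange of a 1,1-dibromoalkene should take the bromine cis to C12, since that is the more compressed halogen and the ether oxygen on C12 chelates magnesium in a five-membered ring; the chelated carbenoid is also the thermodynamic one, so any equilibration converges on it. Iodinolysis with retention then places iodine cis to C12, and the methyl ester is tolerated at –78 °C.

Step 11
Reactants: 17 methyl (5E,7E,9S,11Z)-9-[(Z)-2-bromo-2-iodoethenyl]-9-[(4-methoxybenzyl)oxy]heptadeca-5,7,11-trienoate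
Product: 18 methyl (5E,7E)-7-{(5R)-3-bromo-5-[(4-methoxybenzyl)oxy]-5-[(2Z)-oct-2-en-1-yl]-2-oxocyclopent-3-en-1-ylidene}hept-5-enoate
Conditions: PdCl2(PPh3)2 (5 mol %), CO (3 bar), Et3N (2 equiv), MeCN–THF, 50 °C
Reagents that add atoms: carbon monoxide, [C-]#[O+]
Why: Zerovalent palladium inserts into the C10–I bond (much weaker than C10–Br) and CO inserts to give an α-bromoacryloylpalladium that is held cis to C12 and therefore next to C8. A 5-exo-trig syn acylpalladation of C7=C8 then forms C9–C8 and a π-allylpalladium over C7–C5, and loss of the hydrogen on C8 (β-hydride elimination from the C7 σ-form, helped by Et3N because that hydrogen is now α to the ketone) releases the dienone and zerovalent palladium. The closest known reaction type is the cyclic acylpalladation (carbonylative Heck cyclisation) of (Z)-1-iodo-1,4-dienes to 5-alkylidenecyclopent-2-enones. The cyclopentenone ring is closed in the 5-exo-trig mode at C8, with both bonds to C9 made in this step. No stereocentre is formed, and C12 is a spectator whose four bonds are untouched. Syn addition followed by syn elimination replaces the C8 hydrogen by C9 so that C6 ends trans to C9, which turns the E geometry of C7=C8 in 17 into 7E in 18, and the favoured syn π-allyl keeps C5=C6 E. The step needs C–I over C–Br (bond strength, mild temperature), C8 over C14 (5-exo onto a diene with π-allyl formation against 6-exo onto an isolated alkene), ketone and not ester formation (no alcohol present), and no lactonisation or ionisation at C12 (oxygen masked as an ether).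

Step 12
Reactants: 18 methyl (5E,7E)-7-{(5R)-3-bromo-5-[(4-methoxybenzyl)oxy]-5-[(2Z)-oct-2-en-1-yl]-2-oxocyclopent-3-en-1-ylidene}hept-5-enoate
Product: 19 methyl (5E,7E)-7-{(5R)-3-bromo-5-hydroxy-5-[(2Z)-oct-2-en-1-yl]-2-oxocyclopent-3-en-1-ylidene}hept-5-enoate
Conditions: DDQ, CH2Cl2–pH 7 phosphate buffer, 0 °C
Reagents that add atoms: none
Why: Oxidative cleavage of the 4-methoxybenzyl ether by hydride abstraction at the benzylic carbon and hydrolysis; the C12–O bond is not broken, so the configuration is kept, and the electron-poor dienone and the isolated Z alkene should not be oxidised.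

Step 13
Reactants: 19 methyl (5E,7E)-7-{(5R)-3-bromo-5-hydroxy-5-[(2Z)-oct-2-en-1-yl]-2-oxocyclopent-3-en-1-ylidene}hept-5-enoate
Product: 20 methyl (5E,7E)-7-{(5R)-5-acetoxy-3-bromo-5-[(2Z)-oct-2-en-1-yl]-2-oxocyclopent-3-en-1-ylidene}hept-5-enoate (target)
Conditions: Ac2O, DMAP, CH2Cl2, rt
Reagents that add atoms: acetic anhydride, CC(=O)OC(C)=O
Why: DMAP-catalysed acylation of the tertiary alcohol through the acylpyridinium; the dienone has no enolisable hydrogen, and acylation at oxygen leaves C12 unchanged.

## Compound list

1 | hept-1-yne | CCCCCC#C | starting material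
2 | (±)-2-(chloromethyl)oxirane | ClCC1CO1 | starting material
3 | lithium hept-1-yn-1-ide | CCCCCC#C[Li] | intermediate
4 | (±)-1-chlorodec-4-yn-2-ol | CCCCCC#CCC(O)CCl | intermediate
5 | (±)-(4Z)-1-chlorodec-4-en-2-ol | CCCCC/C=C\CC(O)CCl | intermediate
6 | (4Z)-1-chlorodec-4-en-2-one | CCCCC/C=C\CC(=O)CCl | intermediate
7 | (±)-(5Z)-3-(chloromethyl)undeca-1,5-dien-3-ol (formed as its bromomagnesium alkoxide) | CCCCC/C=C\CC(O)(C=C)CCl | intermediate
8 | (±)-2-ethenyl-2-[(2Z)-oct-2-en-1-yl]oxirane | CCCCC/C=C\CC1(C=C)CO1 | intermediate
9 | (2S,4Z)-2-ethenyl-2-[(4-methoxybenzyl)oxy]dec-4-en-1-ol | CCCCC/C=C\C[C@@](C=C)(OCc1ccc(OC)cc1)CO | intermediate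
10 | methyl hex-5-ynoate | COC(=O)CCCC#C | starting material
11 | chlorobis(cyclopentadienyl)[(1E)-6-methoxy-6-oxohex-1-en-1-yl]zirconium | COC(=O)CCC/C=C/[Zr](Cl)(C1C=CC=C1)C1C=CC=C1 | intermediate
12 | methyl (5E)-6-iodohex-5-enoate | COC(=O)CCC/C=C/I | intermediate
13 | methyl (5E,7E,9S,11Z)-9-(hydroxymethyl)-9-[(4-methoxybenzyl)oxy]heptadeca-5,7,11-trienoate | CCCCC/C=C\C[C@@](/C=C/C=C/CCCC(=O)OC)(OCc1ccc(OC)cc1)CO | intermediate
14 | methyl (5E,7E,9S,11Z)-9-formyl-9-[(4-methoxybenzyl)oxy]heptadeca-5,7,11-trienoate | CCCCC/C=C\C[C@@](/C=C/C=C/CCCC(=O)OC)(OCc1ccc(OC)cc1)C=O | intermediate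
15 | methyl (5E,7E,9S,11Z)-9-(2,2-dibromoethenyl)-9-[(4-methoxybenzyl)oxy]heptadeca-5,7,11-trienoate | CCCCC/C=C\C[C@@](/C=C/C=C/CCCC(=O)OC)(OCc1ccc(OC)cc1)C=C(Br)Br | intermediate
16 | methyl (5E,7E,9S,11Z)-9-[2-bromo-2-(chloromagnesio)ethenyl]-9-[(4-methoxybenzyl)oxy]heptadeca-5,7,11-trienoate, magnesium cis to C12 | CCCCC/C=C\C[C@@](/C=C/C=C/CCCC(=O)OC)(OCc1ccc(OC)cc1)/C=C(\[Mg]Cl)Br | intermediate
17 | methyl (5E,7E,9S,11Z)-9-[(Z)-2-bromo-2-iodoethenyl]-9-[(4-methoxybenzyl)oxy]heptadeca-5,7,11-trienoate | CCCCC/C=C\C[C@@](/C=C/C=C/CCCC(=O)OC)(OCc1ccc(OC)cc1)/C=C(\I)Br | intermediate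
18 | methyl (5E,7E)-7-{(5R)-3-bromo-5-[(4-methoxybenzyl)oxy]-5-[(2Z)-oct-2-en-1-yl]-2-oxocyclopent-3-en-1-ylidene}hept-5-enoate | CCCCC/C=C\C[C@@]1(OCc2ccc(OC)cc2)C=C(Br)C(=O)/C1=C/C=C/CCCC(=O)OC | intermediate
19 | methyl (5E,7E)-7-{(5R)-3-bromo-5-hydroxy-5-[(2Z)-oct-2-en-1-yl]-2-oxocyclopent-3-en-1-ylidene}hept-5-enoate | CCCCC/C=C\C[C@@]1(O)C=C(Br)C(=O)/C1=C/C=C/CCCC(=O)OC | intermediate
20 | methyl (5E,7E)-7-{(5R)-5-acetoxy-3-bromo-5-[(2Z)-oct-2-en-1-yl]-2-oxocyclopent-3-en-1-ylidene}hept-5-enoate | CCCCC/C=C\C[C@@]1(OC(C)=O)C=C(Br)C(=O)/C1=C/C=C/CCCC(=O)OC | target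

## Step count and least certain steps

Total: 13 steps. Longest linear sequence: 12 steps (steps 1–5 and 7–13; step 6 is the side branch).

Step 11 (key step). The most likely failure is further oxidative addition of zerovalent palladium into the C10–Br bond of the product, an activated α-bromoenone, which would lose bromine or give oligomers. A second risk is elimination of palladium hydride from the π-allyl toward C4 instead of C8, giving a deconjugated ketone and eroding the 7E geometry. Fallback: bromine is taken out of the ring-closing step.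
- From 14, olefination with Ph3P=CHI (Stork–Zhao conditions) would give methyl (5E,7E,9S,11Z)-9-[(Z)-2-iodoethenyl]-9-[(4-methoxybenzyl)oxy]heptadeca-5,7,11-trienoate F1.
- The same carbonylative cyclisation, now on the parent 1-iodo-1,4-diene substrate class, would give the bromine-free dienone F2.
- Nucleophilic epoxidation of the ring enone (t-BuOOH, DBU) would give the 10,11-epoxide F3, and MgBr2·OEt2 should open it at C10, the carbon α to the ketone, to the bromohydrin F4.
- Elimination by way of the mesylate F5 (MsCl, Et3N) would return to the route at 18.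

Step 10. The exchange may take the bromine trans to C12, or the carbenoid may lose its geometry before iodination; in both cases the iodine ends on the wrong side and ring closure is impossible. Attack of the Grignard reagent on the ester is a smaller risk. Fallback: C9 is brought in by olefination instead of carbon monoxide, so no stereodefined bromo-iodo-alkene is needed.
- From 14, Horner–Wadsworth–Emmons reaction with 2-(trimethylsilyl)ethyl 2-[bis(2,2,2-trifluoroethoxy)phosphoryl]-2-bromoacetate (NaH, THF, –78 °C; this phosphonate type places the ester cis to C12) would give the (E)-2-bromoacrylate F6.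
- TBAF would free the acid F7, and 1-chloro-N,N,2-trimethylprop-1-en-1-amine would give the acid chloride F8.
- Oxidative addition of zerovalent palladium into the C–Cl bond (Pd(PPh3)4, i-Pr2NEt, CO atmosphere to hold back decarbonylation) would enter the same acylpalladium manifold and close the ring, rejoining the route at 18.

Step 5. With the long C12 substituent, attack at the primary allyl terminus (linear ether) or attack before the π-allyl faces have equilibrated would lower regio- and enantioselectivity. Fallback: resolution instead of asymmetric catalysis.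
- From 8, the same addition with an achiral catalyst (Pd(PPh3)4, Et3B) would give the racemic ether F9.
- Esterification with (S)-2-methoxy-2-phenylacetic acid (DCC, DMAP) would give the diastereomeric esters F10 (from the 2S alcohol) and F11 (from the 2R alcohol), to be separated by chromatography.
- Hydrolysis of F10 (LiOH, THF–H2O) would return to the route at 9.

Step 7. Palladium hydride formed in the Heck cycle may re-add and move the diene or isomerise the Z alkene, and β-alkoxide elimination of the C12 ether from the alkylpalladium would destroy the stereocentre. Fallback: a transmetalation-initiated oxidative Heck coupling at room temperature.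
- From 10, hydroboration with pinacolborane (Cp2Zr(H)Cl cat.) would give the (E)-alkenylboronate F12.
- Coupling of F12 with 9 under divalent palladium (Pd(OAc)2, 1,2-bis(phenylsulfinyl)ethane, benzoquinone, AcOH, dioxane, rt) would rejoin the route at 13.

## Further compounds

F1 | step 11 | methyl (5E,7E,9S,11Z)-9-[(Z)-2-iodoethenyl]-9-[(4-methoxybenzyl)oxy]heptadeca-5,7,11-trienoate | CCCCC/C=C\C[C@@](/C=C/C=C/CCCC(=O)OC)(OCc1ccc(OC)cc1)/C=C\I
F2 | step 11 | methyl (5E,7E)-7-{(5R)-5-[(4-methoxybenzyl)oxy]-5-[(2Z)-oct-2-en-1-yl]-2-oxocyclopent-3-en-1-ylidene}hept-5-enoate | CCCCC/C=C\C[C@@]1(OCc2ccc(OC)cc2)C=CC(=O)/C1=C/C=C/CCCC(=O)OC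
F3 | step 11 | 10,11-epoxide of F2, methyl (5E,7E)-7-{2-[(4-methoxybenzyl)oxy]-2-[(2Z)-oct-2-en-1-yl]-4-oxo-6-oxabicyclo[3.1.0]hexan-3-ylidene}hept-5-enoate (carbinol carbon as in 18, epoxide diastereomers) | CCCCC/C=C\C[C@@]1(OCc2ccc(OC)cc2)C3OC3C(=O)/C1=C/C=C/CCCC(=O)OC
F4 | step 11 | bromohydrin, methyl (5E,7E)-7-{3-bromo-4-hydroxy-5-[(4-methoxybenzyl)oxy]-5-[(2Z)-oct-2-en-1-yl]-2-oxocyclopentylidene}hept-5-enoate (carbinol carbon as in 18, diastereomers at the two new centres) | CCCCC/C=C\C[C@@]1(OCc2ccc(OC)cc2)C(O)C(Br)C(=O)/C1=C/C=C/CCCC(=O)OC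
F5 | step 11 | methanesulfonate of F4 | CCCCC/C=C\C[C@@]1(OCc2ccc(OC)cc2)C(OS(C)(=O)=O)C(Br)C(=O)/C1=C/C=C/CCCC(=O)OC
F6 | step 10 | methyl (5E,7E,9S,11Z)-9-{(1E)-2-bromo-3-oxo-3-[2-(trimethylsilyl)ethoxy]prop-1-en-1-yl}-9-[(4-methoxybenzyl)oxy]heptadeca-5,7,11-trienoate | CCCCC/C=C\C[C@@](/C=C/C=C/CCCC(=O)OC)(OCc1ccc(OC)cc1)/C=C(\C(=O)OCC[Si](C)(C)C)Br
F7 | step 10 | (2E)-2-bromo-3-substituted acrylic acid from F6, carboxyl cis to C12 | CCCCC/C=C\C[C@@](/C=C/C=C/CCCC(=O)OC)(OCc1ccc(OC)cc1)/C=C(\C(O)=O)Br
F8 | step 10 | acid chloride of F7 | CCCCC/C=C\C[C@@](/C=C/C=C/CCCC(=O)OC)(OCc1ccc(OC)cc1)/C=C(\C(Cl)=O)Br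
F9 | step 5 | (±)-(4Z)-2-ethenyl-2-[(4-methoxybenzyl)oxy]dec-4-en-1-ol | CCCCC/C=C\CC(C=C)(OCc1ccc(OC)cc1)CO
F10 | step 5 | (2S,4Z)-2-ethenyl-2-[(4-methoxybenzyl)oxy]dec-4-en-1-yl (2S)-2-methoxy-2-phenylacetate | CCCCC/C=C\C[C@@](C=C)(OCc1ccc(OC)cc1)COC(=O)[C@@H](OC)c1ccccc1
F11 | step 5 | (2R,4Z)-2-ethenyl-2-[(4-methoxybenzyl)oxy]dec-4-en-1-yl (2S)-2-methoxy-2-phenylacetate | CCCCC/C=C\C[C@](C=C)(OCc1ccc(OC)cc1)COC(=O)[C@@H](OC)c1ccccc1
F12 | step 7 | methyl (5E)-6-(4,4,5,5-tetramethyl-1,3,2-dioxaborolan-2-yl)hex-5-enoate | COC(=O)CCC/C=C/B1OC(C)(C)C(C)(C)O1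
A1 | alternative 1 | (4S)-2-bromo-4-[(2Z)-oct-2-en-1-yl]-4-[(trimethylsilyl)oxy]cyclopent-2-en-1-one | CCCCC/C=C\C[C@@]1(O[Si](C)(C)C)C=C(Br)C(=O)C1
A2 | alternative 1 | methyl (5E)-7-oxohept-5-enoate | COC(=O)CCC/C=C/C=O
A3 | alternative 2 | (±)-methyl (5E)-8-{3-bromo-5-[(2Z)-oct-2-en-1-yl]furan-2-yl}-8-hydroxyoct-5-enoate | CCCCC/C=C\Cc1cc(Br)c(C(O)C/C=C/CCCC(=O)OC)o1
A4 | alternative 2 | (±)-methyl (5E)-7-{trans-3-bromo-5-hydroxy-5-[(2Z)-oct-2-en-1-yl]-2-oxocyclopent-3-en-1-yl}hept-5-enoate (one enantiomer drawn) | CCCCC/C=C\C[C@@]1(O)C=C(Br)C(=O)[C@H]1C/C=C/CCCC(=O)OC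
A5 | alternative 3 | methyl (5E)-7-{2-[(2Z)-oct-2-en-1-yl]cyclopenta-2,4-dien-1-ylidene}hept-5-enoate, chain trans to the unsubstituted ring carbon | CCCCC/C=C\CC1=CC=C/C1=C/C=C/CCCC(=O)OC
A6 | alternative 3 | (±)-methyl (5E)-7-{1-[(2Z)-oct-2-en-1-yl]-2,3-dioxabicyclo[2.2.1]hept-5-en-7-ylidene}hept-5-enoate | CCCCC/C=C\CC12OOC(C=C1)/C2=C/C=C/CCCC(=O)OC
A7 | alternative 3 | (±)-methyl (5E,7E)-7-{5-hydroxy-5-[(2Z)-oct-2-en-1-yl]-2-oxocyclopent-3-en-1-ylidene}hept-5-enoate | CCCCC/C=C\CC1(O)C=CC(=O)/C1=C/C=C/CCCC(=O)OC
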